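With p-menthane numbering of the cyclohexane ring, Br (C2, equatorial) and OH (C1, axial) are cis. Anti addition to a limonene-type C1=C2 alkene cannot deliver this, whereas methyl addition anti to Br in an α-bromoketone does. Disconnecting the C1–CH3 and C2–Br bonds therefore uncovers an achiral, Cs-symmetric 4-alkenylcyclohexanone, because C4 is stereogenic in the target only through the difference between C2 and C6. The key step is enantiotopic deprotonation by a chiral lithium amide with in situ silylation. It converts this ketone into one regiodefined (S)-silyl enol ether, fixing C4 and the bromination site, and C2 and C1 are relayed from it. (S)-Linalool, made from geraniol, is attached last by Heck vinylation.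

Key step: step 4

Assumption: the sense of induction of the (R,R)-amide is taken from the 4-alkylcyclohexanone series; should it prove opposite for 6, the equally available (S,S)-amine is used.

Step 1
Reactants: 1 ethyl 1,4-dioxaspiro[4.5]decane-8-carboxylate
Product: 3 8-ethynyl-1,4-dioxaspiro[4.5]decane, via aldehyde 2 (not isolated)
Conditions: DIBAL-H (1.1 equiv), CH2Cl2, −78 °C; MeOH; then K2CO3, dimethyl (1-diazo-2-oxopropyl)phosphonate, −78 °C → rt
Reagents that add atoms: dimethyl (1-diazo-2-oxopropyl)phosphonate (Ohira–Bestmann reagent), COP(=O)(OC)C(=[N+]=[N-])C(C)=O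
Why: Partial DIBAL-H reduction of the ester to the aldehyde stage is followed in the same flask by Ohira–Bestmann (Seyferth–Gilbert) homologation, and no stereocentre is involved because the ring is Cs-symmetric.

Step 2
Reactants: 3 8-ethynyl-1,4-dioxaspiro[4.5]decane
Product: 5 8-[(E)-1-iodoprop-1-en-2-yl]-1,4-dioxaspiro[4.5]decane, via alkenyldimethylalane 4 (not isolated)
Conditions: AlMe3 (2.5 equiv), Cp2ZrCl2 (20 mol %), CH2Cl2, 0 °C → rt; then I2, THF, −30 °C
Reagents that add atoms: trimethylaluminium, C[Al](C)C; iodine, II
Why: Zirconium-catalysed Negishi carboalumination adds CH3 and Al syn across the terminal alkyne with Al at the terminus, and iodinolysis of the C–Al bond with retention fixes the (E)-trisubstituted alkene.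

Step 3
Reactants: 5 8-[(E)-1-iodoprop-1-en-2-yl]-1,4-dioxaspiro[4.5]decane
Product: 6 4-[(E)-1-iodoprop-1-en-2-yl]cyclohexan-1-one
Conditions: 1 M aq HCl, THF, rt
Reagents that add atoms: water, O
Why: Acid-catalysed ketal hydrolysis leaves the alkenyl iodide untouched and releases the achiral, Cs-symmetric ketone needed for the key step.

Step 4
Reactants: 6 4-[(E)-1-iodoprop-1-en-2-yl]cyclohexan-1-one
Product: 8 {[(4S)-4-[(E)-1-iodoprop-1-en-2-yl]cyclohex-1-en-1-yl]oxy}trimethylsilane, via lithium enolate 7 (not isolated)
Conditions: (R,R)-bis(1-phenylethyl)amine (1.2 equiv), n-BuLi (1.15 equiv), THF, −78 → 0 °C; then −100 °C, TMSCl (5 equiv, internal quench), slow addition of 6; Et3N, aq NaHCO3 work-up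
Reagents that add atoms: chlorotrimethylsilane, C[Si](C)(C)Cl
Why: The C2-symmetric lithium amide removes one of the two enantiotopic axial α-protons (C2–Hax versus C6–Hax) of the chair of 6 that carries the alkenyl group equatorial, through a cyclic Li–O/N···H transition state, and enolate 7 is silylated at once by the TMSCl already present, so that it cannot equilibrate by proton transfer. This is the chiral lithium amide asymmetric deprotonation (desymmetrisation) of 4-substituted cyclohexanones, well established for 4-tert-butyl, 4-isopropyl, 4-methyl and 4-phenyl substrates, and the branched sp2 substituent of 6 is sterically close to isopropyl. No ring is closed. The only new stereocentre, C4, becomes (S) solely because the C1=C2 double bond is placed on one side of the former mirror plane, and the controlling element is the reagent: the (R,R)-amide gives the (S)-enol silanes in the 4-alkyl series, which share the CIP ranking of 8. The only selectivity needed is between enantiotopic groups (a Cs-symmetric ketone poses no regio- or diastereochemical question), and it is secured by the conformational lock of the equatorial C4 substituent, the stereoelectronic demand for axial C–H cleavage and the very low temperature. The gain is that the position of Br (C2, not C6), and with it the absolute configuration of C2 and C1 relayed from C4 in steps 5 and 6, is decided in this one operation.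

Step 5
Reactants: 8 {[(4S)-4-[(E)-1-iodoprop-1-en-2-yl]cyclohex-1-en-1-yl]oxy}trimethylsilane
Product: 10 (2S,4S)-2-bromo-4-[(E)-1-iodoprop-1-en-2-yl]cyclohexan-1-one (cis; Br equatorial), via trans-bromoketone 9 (not isolated)
Conditions: NBS (1.0 equiv), THF, −78 °C; then LiBr (3 equiv), DMF, rt; chromatography, recovered 9 re-equilibrated
Reagents that add atoms: N-bromosuccinimide, O=C1CCC(=O)N1Br; lithium bromide (degenerate Br exchange), [Li+].[Br-]
Why: Electrophilic α-bromination of the silyl enol ether places Br only on C2 (stereoelectronically axial attack should give trans-9), and Finkelstein-type degenerate SN2 exchange with bromide then inverts C2 reversibly without touching C4 or moving the halogen, so that the more polar equatorial bromide 10 should accumulate in the polar, Li+-rich medium.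

Step 6
Reactants: 10 (2S,4S)-2-bromo-4-[(E)-1-iodoprop-1-en-2-yl]cyclohexan-1-one
Product: 11 (1R,2S,4S)-2-bromo-4-[(E)-1-iodoprop-1-en-2-yl]-1-methylcyclohexan-1-ol
Conditions: MeMgBr (1.3 equiv), Et2O, −78 °C; quench at −78 °C with pH 7 buffer
Reagents that add atoms: methylmagnesium bromide, C[Mg]Br
Why: In this Grignard 1,2-addition under polar Felkin–Anh/Cornforth control, CH3 enters the carbonyl face anti to C2–Br, which is also the equatorial trajectory preferred by small methyl nucleophiles on the diequatorial chair, so C1 should form with CH3 equatorial and OH axial (the classical cis-halohydrin outcome), while the cold quench forestalls semipinacol ring contraction.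

Step 7
Reactants: 12 geraniol
Product: 13 (2S,3S)-2,3-epoxygeraniol
Conditions: Ti(OiPr)4 (5 mol %), L-(+)-diethyl tartrate (7 mol %), t-BuOOH (1.5 equiv), 4 Å MS, CH2Cl2, −20 °C
Reagents that add atoms: tert-butyl hydroperoxide, CC(C)(C)OO
Why: In the Sharpless asymmetric epoxidation the titanium–tartrate complex binds the allylic alcohol, so only the C2=C3 alkene reacts, and L-(+)-DET delivers oxygen to the face that gives the (2S,3S)-epoxide, which sets the future carbinol centre.

Step 8
Reactants: 13 (2S,3S)-2,3-epoxygeraniol
Product: 14 (2R,3S)-2-(iodomethyl)-3-methyl-3-(4-methylpent-3-en-1-yl)oxirane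
Conditions: PPh3, I2, imidazole, Et2O–MeCN, 0 °C
Reagents that add atoms: iodine, II
Why: Appel-type iodination of the primary alcohol by SN2 at CH2 leaves the epoxide and both stereocentres untouched (the C2 descriptor changes to R only through CIP ranking).

Step 9
Reactants: 14 (2R,3S)-2-(iodomethyl)-3-methyl-3-(4-methylpent-3-en-1-yl)oxirane
Product: 15 (S)-(+)-linalool
Conditions: activated Zn dust, EtOH, 60 °C
Reagents that add atoms: none
Why: Two-electron reduction of the C–I bond by zinc triggers reductive β-elimination (Boord-type fragmentation) with opening of the C2–O bond, which unmasks the vinyl group while the C3–O bond and the (S) configuration from step 7 are retained.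

Step 10
Reactants: 11 (1R,2S,4S)-2-bromo-4-[(E)-1-iodoprop-1-en-2-yl]-1-methylcyclohexan-1-ol; 15 (S)-(+)-linalool (2 equiv)
Product: 16 (1R,2S,4S)-2-bromo-4-[(2E,4E,6S)-6-hydroxy-6,10-dimethylundeca-2,4,9-trien-2-yl]-1-methylcyclohexan-1-ol (target)
Conditions: Pd(OAc)2 (10 mol %), n-Bu4NCl, NaHCO3, DMF, 35–40 °C, dark; Et3N-deactivated silica
Reagents that add atoms: none
Why: In this ligand-free, phase-transfer Heck vinylation of a tertiary allylic alcohol, oxidative addition occurs only at the C(sp2)–I bond with retention of the (E) geometry, syn-carbopalladation puts the alkenyl group on the unhindered CH2 terminus of 15, and the only β-hydrogen available (the carbinol carbon has none) gives the new (E)-alkene without touching the carbinol centre, the secondary C–Br bond or the trisubstituted alkene.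

Compound list
1 | ethyl 1,4-dioxaspiro[4.5]decane-8-carboxylate | CCOC(=O)C1CCC2(CC1)OCCO2 | starting material
2 | 1,4-dioxaspiro[4.5]decane-8-carbaldehyde | O=CC1CCC2(CC1)OCCO2 | intermediate
3 | 8-ethynyl-1,4-dioxaspiro[4.5]decane | C#CC1CCC2(CC1)OCCO2 | intermediate
4 | [(E)-2-(1,4-dioxaspiro[4.5]decan-8-yl)prop-1-en-1-yl]dimethylalane | C[Al](C)/C=C(\C)C1CCC2(CC1)OCCO2 | intermediate
5 | 8-[(E)-1-iodoprop-1-en-2-yl]-1,4-dioxaspiro[4.5]decane | I/C=C(\C)C1CCC2(CC1)OCCO2 | intermediate
6 | 4-[(E)-1-iodoprop-1-en-2-yl]cyclohexan-1-one | I/C=C(\C)C1CCC(=O)CC1 | intermediate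
7 | lithium (4S)-4-[(E)-1-iodoprop-1-en-2-yl]cyclohex-1-en-1-olate | I/C=C(\C)[C@H]1CCC(O[Li])=CC1 | intermediate
8 | {[(4S)-4-[(E)-1-iodoprop-1-en-2-yl]cyclohex-1-en-1-yl]oxy}trimethylsilane | I/C=C(\C)[C@H]1CCC(O[Si](C)(C)C)=CC1 | intermediate
9 | (2R,4S)-2-bromo-4-[(E)-1-iodoprop-1-en-2-yl]cyclohexan-1-one (trans, Br axial) | I/C=C(\C)[C@H]1CCC(=O)[C@H](Br)C1 | intermediate
10 | (2S,4S)-2-bromo-4-[(E)-1-iodoprop-1-en-2-yl]cyclohexan-1-one (cis, Br equatorial) | I/C=C(\C)[C@H]1CCC(=O)[C@@H](Br)C1 | intermediate
11 | (1R,2S,4S)-2-bromo-4-[(E)-1-iodoprop-1-en-2-yl]-1-methylcyclohexan-1-ol | I/C=C(\C)[C@H]1CC[C@@](C)(O)[C@@H](Br)C1 | intermediate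
12 | geraniol | CC(C)=CCC/C(C)=C/CO | starting material
13 | (2S,3S)-2,3-epoxygeraniol | CC(C)=CCC[C@]1(C)O[C@H]1CO | intermediate
14 | (2R,3S)-2-(iodomethyl)-3-methyl-3-(4-methylpent-3-en-1-yl)oxirane | CC(C)=CCC[C@]1(C)O[C@H]1CI | intermediate
15 | (S)-(+)-linalool | CC(C)=CCC[C@](C)(O)C=C | intermediate
16 | (1R,2S,4S)-2-bromo-4-[(2E,4E,6S)-6-hydroxy-6,10-dimethylundeca-2,4,9-trien-2-yl]-1-methylcyclohexan-1-ol | CC(C)=CCC[C@](C)(O)/C=C/C=C(\C)[C@H]1CC[C@@](C)(O)[C@@H](Br)C1 | target

Total step count: 10. Longest linear sequence: 7 (steps 1–6 and 10, from 1).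

Steps most likely to fail

Step 4. The risk is insufficient discrimination between the enantiotopic α-protons, or partial proton-transfer equilibration of the enolate. Any residual ring enantiomer would become a diastereomer only after step 10.
- The fallback sets out from 6 and comes back at 10. It stores the same stereochemical information by enzymatic resolution instead of chiral-base chemistry.
- Ketone 6 is converted (isopropenyl acetate, cat. TsOH, reflux) into the racemic enol ester 4-[(E)-1-iodoprop-1-en-2-yl]cyclohex-1-en-1-yl acetate F1.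
- A lipase chosen by screening (n-BuOH, iPr2O) transesterifies the (R)-enantiomer faster, which regenerates achiral 6 for recycling. The reaction is run until the remaining (4S)-4-[(E)-1-iodoprop-1-en-2-yl]cyclohex-1-en-1-yl acetate F2 is enantiopure.
- Bromination of the enol acetate with NBS in wet THF gives 9, which is equilibrated with LiBr/DMF as in step 5 to 10.

Step 5. The risk is an axial/equatorial equilibrium that does not lie far enough on the equatorial side, loss of HBr to the enone, or halogen migration that erodes the stereochemical information.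
- The fallback sets out from the 9/10 mixture and comes back at 10. It replaces thermodynamic control by kinetic protonation.
- Soft enolisation towards the more acidic CHBr position (TMSOTf, Et3N, CH2Cl2, 0 °C) gives {[(4S)-2-bromo-4-[(E)-1-iodoprop-1-en-2-yl]cyclohex-1-en-1-yl]oxy}trimethylsilane F3.
- Fluoride cleavage at −78 °C in the presence of a proton source (TBAF, AcOH, THF) protonates C2 along the axial trajectory, which leaves Br equatorial and cis to the C4 substituent.

Step 10. The risk is sluggish insertion into the hindered allylic alcohol, scrambling of alkene geometry through Pd–H or π-allyl species, or degradation of the bromohydrin on prolonged warming.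
- The fallback sets out from 13 (with 11 as partner) and comes back at 16. It forms the same C–C bond by Stille coupling.
- Appel chlorination of 13 (PPh3, CCl4) gives (2R,3S)-2-(chloromethyl)-3-methyl-3-(4-methylpent-3-en-1-yl)oxirane F4.
- Base-induced double elimination (LDA, 3 equiv, THF, −35 °C) gives (S)-3,7-dimethyloct-6-en-1-yn-3-ol F5.
- Palladium-catalysed hydrostannation (Bu3SnH, PdCl2(PPh3)2) gives (S,E)-3,7-dimethyl-1-(tributylstannyl)octa-1,6-dien-3-ol F6.
- F6 couples with 11 at room temperature (Pd2(dba)3, AsPh3, NMP) with retention at both alkenes.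

Further compounds
F1 | step 4 | 4-[(E)-1-iodoprop-1-en-2-yl]cyclohex-1-en-1-yl acetate (racemic) | CC(=O)OC1=CCC(CC1)/C(C)=C/I
F2 | step 4 | (4S)-4-[(E)-1-iodoprop-1-en-2-yl]cyclohex-1-en-1-yl acetate | I/C=C(\C)[C@H]1CCC(OC(C)=O)=CC1
F3 | step 5 | {[(4S)-2-bromo-4-[(E)-1-iodoprop-1-en-2-yl]cyclohex-1-en-1-yl]oxy}trimethylsilane | I/C=C(\C)[C@H]1CCC(O[Si](C)(C)C)=C(Br)C1
F4 | step 10 | (2R,3S)-2-(chloromethyl)-3-methyl-3-(4-methylpent-3-en-1-yl)oxirane | CC(C)=CCC[C@]1(C)O[C@H]1CCl
F5 | step 10 | (S)-3,7-dimethyloct-6-en-1-yn-3-ol | CC(C)=CCC[C@](C)(O)C#C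
F6 | step 10 | (S,E)-3,7-dimethyl-1-(tributylstannyl)octa-1,6-dien-3-ol | CC(C)=CCC[C@](C)(O)/C=C/[Sn](CCCC)(CCCC)CCCC
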